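**Retrosynthetic overview** (chain numbered C1 = ester carbonyl to C17 = CH2 next to the furan)
1. The C6 carboxyl is put in last: (Z)-vinyl bromide + CO/H2O under Pd, with retention, so no protecting group is needed.
2. C2=C3 comes from an (E)-selective Wittig reaction on an aldehyde that is unmasked from the ester of the homoenolate unit.
3. Key bond C5–C6: gem-dibromoalkene + zinc ester homoenolate BrZnCH2CH2CO2Et; the trans-selective Pd coupling fixes the C6=C7 geometry and leaves the cis bromide as the carboxyl precursor.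
4. The gem-dibromoalkene comes from the C7 aldehyde, made from an allylic bromide and an acetaldehyde aza-enolate; C16–C17 comes from furan-3-ylmethyl Grignard + the allylic acetate of 8-hydroxygeranyl acetate (SeO2 oxidation of geranyl acetate).
5. No ring is formed; the furan is bought as furan-3-ylmethanol.

Assumption: the target has no stereocentre and is achiral, so "single enantiomer" is read as the single geometric isomer drawn (2E,6Z,10E,14E in the numbering above).

**Step 1**
Reactants: 1 geranyl acetate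
Product: 2 (2E,6E)-8-hydroxy-3,7-dimethylocta-2,6-dien-1-yl acetate
Conditions: SeO2 (cat.), tBuOOH (70% aq.), salicylic acid (cat.), CH2Cl2, rt
Reagents that add atoms: selenium dioxide, O=[Se]=O (transfers the oxygen, catalytic); tert-butyl hydroperoxide, CC(C)(C)OO (re-oxidant, net oxygen source)
Why: Riley allylic oxidation (ene reaction, then [2,3]-sigmatropic shift) attacks only the (E)-methyl group of the electron-rich terminal alkene, because the 2,3-alkene is deactivated by the allylic acetate, and gives the (6E)-allylic alcohol.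

**Step 2**
Reactants: 3 furan-3-ylmethanol
Product: 4 3-(chloromethyl)furan
Conditions: SOCl2, pyridine, Et2O, −10 → 0 °C; used at once
Reagents that add atoms: thionyl chloride, ClS(Cl)=O
Why: Chlorodehydroxylation through the chlorosulfite (SN2 by chloride) works at this primary furylmethyl position, and pyridine traps HCl so the acid-sensitive furan survives.

**Step 3**
Reactants: 4 3-(chloromethyl)furan; 2 (2E,6E)-8-hydroxy-3,7-dimethylocta-2,6-dien-1-yl acetate
Product: 6 (2E,6E)-9-(furan-3-yl)-2,6-dimethylnona-2,6-dien-1-ol, via (furan-3-ylmethyl)magnesium chloride 5 (not isolated)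
Conditions: Mg turnings, THF, 0 °C; then 2 (0.4 equiv), Li2CuCl4 (5 mol %), THF, −20 → 0 °C; aq. NH4Cl
Reagents that add atoms: none
Why: Grignard formation followed by Li2CuCl4-catalysed SN2 coupling at the primary allylic acetate (Kochi–Schlosser type) attacks the unhindered alpha carbon and keeps the (E)-alkene, the first equivalent of Grignard reagent only deprotonating the hydroxyl.

**Step 4**
Reactants: 6 (2E,6E)-9-(furan-3-yl)-2,6-dimethylnona-2,6-dien-1-ol
Product: 7 3-[(3E,7E)-9-bromo-4,8-dimethylnona-3,7-dien-1-yl]furan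
Conditions: CBr4, PPh3, CH2Cl2, −20 → 0 °C; used at once
Reagents that add atoms: carbon tetrabromide, BrC(Br)(Br)Br
Why: Appel reaction, in which bromide displaces the oxyphosphonium group by SN2 at the primary allylic carbon under neutral conditions that spare the furan and the alkene geometry.

**Step 5**
Reactants: 8 acetaldehyde; 9 tert-butylamine
Product: 10 (E)-N-tert-butylethanimine
Conditions: neat, 0 °C; then KOH pellets; distil
Reagents that add atoms: none
Why: Imine condensation of an aldehyde with a hindered primary amine, with KOH taking up the water and the tert-butyl group suppressing self-condensation.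

**Step 6**
Reactants: 7 3-[(3E,7E)-9-bromo-4,8-dimethylnona-3,7-dien-1-yl]furan; 10 (E)-N-tert-butylethanimine
Product: 13 (4E,8E)-11-(furan-3-yl)-4,8-dimethylundeca-4,8-dienal, via lithiated imine 11 (not isolated), via alkylated imine 12 (not isolated)
Conditions: 10 (1.2 equiv), LiN(iPr)2, THF, −78 → 0 °C; then 7, −78 °C → rt; then CH3CO2H/CH3CO2Na buffer (pH 4.5), rt
Reagents that add atoms: water, O
Why: Aza-enolate (metalated imine) alkylation by SN2 at the primary allylic bromide gives clean mono-C-alkylation without aldehyde self-condensation, and mild buffered hydrolysis then frees the aldehyde.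

**Step 7**
Reactants: 13 (4E,8E)-11-(furan-3-yl)-4,8-dimethylundeca-4,8-dienal
Product: 14 3-[(3E,7E)-12,12-dibromo-4,8-dimethyldodeca-3,7,11-trien-1-yl]furan
Conditions: CBr4, PPh3, Zn dust, CH2Cl2, rt, 24 h; then 13, rt
Reagents that add atoms: carbon tetrabromide, BrC(Br)(Br)Br
Why: Corey–Fuchs (Ramirez) dibromo-olefination, a Wittig reaction of the aldehyde with Ph3P=CBr2 made in the flask, with Zn keeping the medium neutral for the furan.

**Step 8** (key step)
Reactants: 14 3-[(3E,7E)-12,12-dibromo-4,8-dimethyldodeca-3,7,11-trien-1-yl]furan; 15 ethyl 3-bromopropanoate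
Product: 17 ethyl (4Z,8E,12E)-4-bromo-15-(furan-3-yl)-8,12-dimethylpentadeca-4,8,12-trienoate, via zinc homoenolate 16 (not isolated)
Conditions: 15, Zn dust, LiCl, THF, 40 °C; then 14 (0.8 equiv), PdCl2(DPEphos) (5 mol %), THF/NMP, 0 → 23 °C
Reagents that add atoms: none
Why: Negishi coupling of a zinc ester homoenolate (the β-carbon of the propanoate as nucleophile) with the gem-dibromoalkene, in which zerovalent palladium inserts into the less hindered C–Br bond trans to the chain, so the new C5–C6 bond ends up trans to C8 and the bromide cis to C8 is kept, which fixes the C6=C7 geometry.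

**Step 9**
Reactants: 17 ethyl (4Z,8E,12E)-4-bromo-15-(furan-3-yl)-8,12-dimethylpentadeca-4,8,12-trienoate; 18 methyl 2-(triphenylphosphoranylidene)propanoate
Product: 20 methyl (2E,6Z,10E,14E)-6-bromo-17-(furan-3-yl)-2,10,14-trimethylheptadeca-2,6,10,14-tetraenoate, via bromo aldehyde 19 (not isolated)
Conditions: iBu2AlH (1.1 equiv), CH2Cl2, −78 °C; then 18 (1.6 equiv), −78 °C → rt, 16 h; aq. KNaC4H4O6
Reagents that add atoms: none
Why: Partial ester reduction stops at the aluminium hemiacetal at −78 °C, and the aldehyde released on warming undergoes Wittig olefination with the stabilised ylide, which gives the (E)-trisubstituted enoate.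

**Step 10**
Reactants: 20 methyl (2E,6Z,10E,14E)-6-bromo-17-(furan-3-yl)-2,10,14-trimethylheptadeca-2,6,10,14-tetraenoate
Product: 21 furospongin-4, (2Z,6E,10E)-13-(furan-3-yl)-2-[(3E)-5-methoxy-4-methyl-5-oxopent-3-en-1-yl]-6,10-dimethyltrideca-2,6,10-trienoic acid
Conditions: Pd(OAc)2 (5 mol %), Xantphos (6 mol %), CO (3 atm), H2O, Et3N, DMF, 60 °C; then aq. citric acid
Reagents that add atoms: carbon monoxide, [C-]#[O+]; water, O
Why: Pd-catalysed hydroxycarbonylation of the vinyl bromide (oxidative addition, CO insertion, hydrolysis of the acyl-palladium) goes with retention, so CO2H takes the place of Br cis to C8, and Et3N/water does not touch the methyl ester.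

**Compound list**
1 | geranyl acetate [(2E)-3,7-dimethylocta-2,6-dien-1-yl acetate] | CC(C)=CCC/C(C)=C/COC(C)=O | starting material
2 | (2E,6E)-8-hydroxy-3,7-dimethylocta-2,6-dien-1-yl acetate | OC/C(C)=C/CC/C(C)=C/COC(C)=O | intermediate
3 | furan-3-ylmethanol | OCc1ccoc1 | starting material
4 | 3-(chloromethyl)furan | ClCc1ccoc1 | intermediate
5 | (furan-3-ylmethyl)magnesium chloride | Cl[Mg]Cc1ccoc1 | intermediate
6 | (2E,6E)-9-(furan-3-yl)-2,6-dimethylnona-2,6-dien-1-ol | OC/C(C)=C/CC/C(C)=C/CCc1ccoc1 | intermediate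
7 | 3-[(3E,7E)-9-bromo-4,8-dimethylnona-3,7-dien-1-yl]furan | BrC/C(C)=C/CC/C(C)=C/CCc1ccoc1 | intermediate
8 | acetaldehyde | CC=O | starting material
9 | tert-butylamine | CC(C)(C)N | starting material
10 | (E)-N-tert-butylethanimine | C/C=N/C(C)(C)C | intermediate
11 | lithium N-tert-butyl-N-vinylamide (lithiated imine) | [Li]N(C=C)C(C)(C)C | intermediate
12 | (1E,4E,8E)-N-tert-butyl-11-(furan-3-yl)-4,8-dimethylundeca-4,8-dien-1-imine | CC(C)(C)/N=C/CC/C(C)=C/CC/C(C)=C/CCc1ccoc1 | intermediate
13 | (4E,8E)-11-(furan-3-yl)-4,8-dimethylundeca-4,8-dienal | O=CCC/C(C)=C/CC/C(C)=C/CCc1ccoc1 | intermediate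
14 | 3-[(3E,7E)-12,12-dibromo-4,8-dimethyldodeca-3,7,11-trien-1-yl]furan | BrC(Br)=CCC/C(C)=C/CC/C(C)=C/CCc1ccoc1 | intermediate
15 | ethyl 3-bromopropanoate | CCOC(=O)CCBr | starting material
16 | (3-ethoxy-3-oxopropyl)zinc bromide | CCOC(=O)CC[Zn]Br | intermediate
17 | ethyl (4Z,8E,12E)-4-bromo-15-(furan-3-yl)-8,12-dimethylpentadeca-4,8,12-trienoate | CCOC(=O)CC/C(Br)=C/CC/C(C)=C/CC/C(C)=C/CCc1ccoc1 | intermediate
18 | methyl 2-(triphenylphosphoranylidene)propanoate | COC(=O)C(C)=P(c1ccccc1)(c1ccccc1)c1ccccc1 | starting material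
19 | (4Z,8E,12E)-4-bromo-15-(furan-3-yl)-8,12-dimethylpentadeca-4,8,12-trienal | O=CCC/C(Br)=C/CC/C(C)=C/CC/C(C)=C/CCc1ccoc1 | intermediate
20 | methyl (2E,6Z,10E,14E)-6-bromo-17-(furan-3-yl)-2,10,14-trimethylheptadeca-2,6,10,14-tetraenoate | COC(=O)/C(C)=C/CC/C(Br)=C/CC/C(C)=C/CC/C(C)=C/CCc1ccoc1 | intermediate
21 | furospongin-4 | COC(=O)/C(C)=C/CC/C(=C/CC/C(C)=C/CC/C(C)=C/CCc1ccoc1)C(=O)O | target

**Step count**
Total: 10 steps. Longest linear sequence: 8 steps (1, 3, 4, 6, 7, 8, 9, 10).

**Steps most likely to fail, with fallbacks**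

Step 8. The chelated zinc homoenolate transmetalates slowly, so a second alkylation or loss of trans-selectivity can compete. The fallback replaces the cross-coupling by a (Z)-selective α-iodo-Wittig olefination and sets out from aldehyde 13. Bought (3-ethoxycarbonylpropyl)triphenylphosphonium bromide is deprotonated with NaN(SiMe3)2, iodinated with I2 and deprotonated again (THF, −78 °C) to the α-iodo ylide ethyl 4-iodo-4-(triphenylphosphoranylidene)butanoate F1. With 13 this gives ethyl (4Z,8E,12E)-15-(furan-3-yl)-4-iodo-8,12-dimethylpentadeca-4,8,12-trienoate F2. Treatment with iBu2AlH and then ylide 18, as in step 9, passes through (4Z,8E,12E)-15-(furan-3-yl)-4-iodo-8,12-dimethylpentadeca-4,8,12-trienal F3 to methyl (2E,6Z,10E,14E)-17-(furan-3-yl)-6-iodo-2,10,14-trimethylheptadeca-2,6,10,14-tetraenoate F4. Hydroxycarbonylation as in step 10 brings this fallback back to the route at 21.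

Step 10. The vinylpalladium intermediate sits cis to the C8–C11 chain and can add 5-exo to the C10=C11 alkene before CO inserts, and the less stable (Z)-acid could isomerise. The fallback puts the carboxyl in by bromine–lithium exchange and CO2 before any ester is present, using a propanal homoenolate in place of the ester homoenolate; it sets out from dibromide 14. Coupling with bought [2-(1,3-dioxolan-2-yl)ethyl]zinc bromide under the step 8 conditions gives 2-[(3Z,7E,11E)-3-bromo-14-(furan-3-yl)-7,11-dimethyltetradeca-3,7,11-trien-1-yl]-1,3-dioxolane F5. tBuLi (2 equiv, Et2O, −78 °C) gives the vinyllithium 2-[(3E,7E,11E)-14-(furan-3-yl)-3-lithio-7,11-dimethyltetradeca-3,7,11-trien-1-yl]-1,3-dioxolane F6, which is quenched with CO2 to (2Z,6E,10E)-2-[2-(1,3-dioxolan-2-yl)ethyl]-13-(furan-3-yl)-6,10-dimethyltrideca-2,6,10-trienoic acid F7. Aqueous HCl in THF frees (2Z,6E,10E)-13-(furan-3-yl)-6,10-dimethyl-2-(3-oxopropyl)trideca-2,6,10-trienoic acid F8, and Wittig reaction with 18 (2.2 equiv, CH2Cl2, rt) returns to the route at 21.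

Step 3. Wurtz dimerisation during Grignard formation, attack of the Grignard reagent on the acetate carbonyl, or some SN2′ product can lower the yield. The fallback reverses the order of coupling and oxidation; it sets out from 4 and comes back at 6. Grignard reagent 5 (from 4) is coupled with bought geranyl chloride (Li2CuCl4, THF, 0 °C) to dendrolasin, 3-[(3E)-4,8-dimethylnona-3,7-dien-1-yl]furan F9. Its terminal (E)-methyl group is then oxidised with SeO2 (cat.)/tBuOOH as in step 1 to give 6.

**Further compounds**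
F1 | step 8 | ethyl 4-iodo-4-(triphenylphosphoranylidene)butanoate | CCOC(=O)CCC(I)=P(c1ccccc1)(c1ccccc1)c1ccccc1
F2 | step 8 | ethyl (4Z,8E,12E)-15-(furan-3-yl)-4-iodo-8,12-dimethylpentadeca-4,8,12-trienoate | CCOC(=O)CC/C(I)=C/CC/C(C)=C/CC/C(C)=C/CCc1ccoc1
F3 | step 8 | (4Z,8E,12E)-15-(furan-3-yl)-4-iodo-8,12-dimethylpentadeca-4,8,12-trienal | O=CCC/C(I)=C/CC/C(C)=C/CC/C(C)=C/CCc1ccoc1
F4 | step 8 | methyl (2E,6Z,10E,14E)-17-(furan-3-yl)-6-iodo-2,10,14-trimethylheptadeca-2,6,10,14-tetraenoate | COC(=O)/C(C)=C/CC/C(I)=C/CC/C(C)=C/CC/C(C)=C/CCc1ccoc1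
F5 | step 10 | 2-[(3Z,7E,11E)-3-bromo-14-(furan-3-yl)-7,11-dimethyltetradeca-3,7,11-trien-1-yl]-1,3-dioxolane | O1CCOC1CC/C(Br)=C/CC/C(C)=C/CC/C(C)=C/CCc1ccoc1
F6 | step 10 | 2-[(3E,7E,11E)-14-(furan-3-yl)-3-lithio-7,11-dimethyltetradeca-3,7,11-trien-1-yl]-1,3-dioxolane | O1CCOC1CC/C([Li])=C/CC/C(C)=C/CC/C(C)=C/CCc1ccoc1
F7 | step 10 | (2Z,6E,10E)-2-[2-(1,3-dioxolan-2-yl)ethyl]-13-(furan-3-yl)-6,10-dimethyltrideca-2,6,10-trienoic acid | O1CCOC1CC/C(=C/CC/C(C)=C/CC/C(C)=C/CCc1ccoc1)C(=O)O
F8 | step 10 | (2Z,6E,10E)-13-(furan-3-yl)-6,10-dimethyl-2-(3-oxopropyl)trideca-2,6,10-trienoic acid | O=CCC/C(=C/CC/C(C)=C/CC/C(C)=C/CCc1ccoc1)C(=O)O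
F9 | step 3 | dendrolasin, 3-[(3E)-4,8-dimethylnona-3,7-dien-1-yl]furan | CC(C)=CCC/C(C)=C/CCc1ccoc1
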